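The disconnection on which everything rests is the bond between the benzylic CH2 of the ethylene tether and C1 of the guaiacyl ring (ring A). The key step exploits the unbranched CH2–CH2 link between that ring and C6 of the oxane (ring B): it is the formal anti-Markovnikov hydroarylation product of a C6 vinyl group. One flask therefore carries out 9-BBN hydroboration of the vinyl-oxane, B-alkyl Suzuki–Miyaura coupling with benzyl-protected 4-bromoguaiacol and loss of the ester that masks the C4 oxygen. The precursor, a 2-aryl-6-vinyl-oxan-4-yl 4-nitrobenzoate with all three stereocenters in place, comes from a Prins cyclisation of (R)-hexa-1,5-dien-3-ol with the protected aryl aldehyde and Mitsunobu inversion at C4.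

Key step: step 6

Assumption: the target is read as (2S,4S,6S) at ring B, that is 2,6-cis with the C4 hydroxyl axial and trans to both ring substituents; ring A is the 4-hydroxy-3-methoxyphenyl ring, ring B the oxane (O1, C2–C6) and ring C the 3,4-dihydroxy-5-methoxyphenyl ring on C2.

Step 1
Reactants: 1 3,4-dihydroxy-5-methoxybenzaldehyde
Product: 2 3,4-bis(benzyloxy)-5-methoxybenzaldehyde
Conditions: BnBr, K2CO3, DMF, 60 °C, under N2
Reagents that add atoms: benzyl bromide BrCc1ccccc1
Why: Williamson ether synthesis (SN2 of both phenoxides on benzyl bromide) masks the catechol of ring C as ethers that should survive acid, base and boranes, the aldehyde staying untouched.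

Step 2
Reactants: 3 acrolein (prop-2-enal)
Product: 5 (R)-hexa-1,5-dien-3-ol, via dienyl diisopinocampheylborinate 4 (not isolated)
Conditions: (+)-Ipc2B(allyl), Et2O, −78 °C; then 3 M NaOH, 30% H2O2, 0 °C to rt
Reagents that add atoms: (+)-B-allyldiisopinocampheylborane C=CCB([C@H]1C[C@H]2C[C@@H]([C@@H]1C)C2(C)C)[C@H]1C[C@H]2C[C@@H]([C@@H]1C)C2(C)C
Why: Brown allylation, in which the allyl group is transferred through a six-membered chair transition state and the isopinocampheyl groups derived from (−)-α-pinene direct attack to the aldehyde face that gives the (R)-carbinol (the future C6 of ring B), the borinate 4 being cleaved by the oxidative work-up.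

Step 3
Reactants: 2 3,4-bis(benzyloxy)-5-methoxybenzaldehyde, 5 (R)-hexa-1,5-dien-3-ol
Product: 7 (2S,4R,6R)-2-[3,4-bis(benzyloxy)-5-methoxyphenyl]-6-ethenyloxan-4-ol (all-cis; hydroxyl equatorial), via all-cis 4-trifluoroacetate 6 (not isolated)
Conditions: TFA, CH2Cl2, 0 °C to rt; then K2CO3, MeOH, rt
Reagents that add atoms: trifluoroacetic acid OC(=O)C(F)(F)F
Why: Prins cyclisation, in which condensation gives the (E)-oxocarbenium ion that closes 6-endo through a chair with the vinyl and aryl groups equatorial and trifluoroacetate captures the C4 cation equatorially, so that C2 and C4 are set all-cis relative to the C6 center brought in by 5, before methanolysis of 6 frees the alcohol.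

Step 4
Reactants: 7 (2S,4R,6R)-2-[3,4-bis(benzyloxy)-5-methoxyphenyl]-6-ethenyloxan-4-ol
Product: 8 (2S,4S,6R)-2-[3,4-bis(benzyloxy)-5-methoxyphenyl]-6-ethenyloxan-4-yl 4-nitrobenzoate (ester axial; trans to the C2 aryl and C6 vinyl groups)
Conditions: 4-nitrobenzoic acid, PPh3, DIAD, THF, 0 °C to rt
Reagents that add atoms: 4-nitrobenzoic acid OC(=O)c1ccc(cc1)[N+](=O)[O-]
Why: Mitsunobu reaction, in which SN2 displacement of the equatorial oxyphosphonium group by 4-nitrobenzoate inverts C4 and places the oxygen axial as in the target.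

Step 5
Reactants: 9 4-bromo-2-methoxyphenol
Product: 10 1-(benzyloxy)-4-bromo-2-methoxybenzene
Conditions: BnBr, K2CO3, acetone, reflux
Reagents that add atoms: benzyl bromide BrCc1ccccc1
Why: Williamson ether synthesis protects the ring A phenol so that the aryl bromide enters the coupling as a neutral, non-acidic partner.

Step 6
Reactants: 8 (2S,4S,6R)-2-[3,4-bis(benzyloxy)-5-methoxyphenyl]-6-ethenyloxan-4-yl 4-nitrobenzoate, 10 1-(benzyloxy)-4-bromo-2-methoxybenzene
Product: 13 (2S,4S,6S)-2-[3,4-bis(benzyloxy)-5-methoxyphenyl]-6-{2-[4-(benzyloxy)-3-methoxyphenyl]ethyl}oxan-4-ol, via B-alkyl-9-BBN adduct 11 (not isolated), via coupled 4-nitrobenzoate 12 (not isolated)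
Conditions: 9-BBN, THF, 0 °C to rt; then 10, PdCl2(dppf) (5 mol %; dppf = 1,1'-bis(diphenylphosphino)ferrocene), 3 M aq NaOH, THF, 65 °C; then MeOH, 50 °C
Reagents that add atoms: none
Why: 9-BBN adds syn and anti-Markovnikov across the vinyl group on C6 of ring B to give the primary B-alkylborane 11; zerovalent palladium generated from PdCl2(dppf) then inserts into the C–Br bond of 10, hydroxide converts 11 into a borate that hands its primary alkyl group to the arylpalladium bromide, and reductive elimination forges the bond between the benzylic CH2 and C1 of ring A, after which the same hydroxide saponifies the 4-nitrobenzoate of 12. The closest known reaction type is the one-pot hydroboration/B-alkyl Suzuki–Miyaura coupling of a terminal alkene with an aryl bromide. No ring is closed and no stereocenter is formed: C2, C4 and C6 of ring B are spectators and none of them becomes trigonal. The step needs terminal regioselectivity in the hydroboration, which the bulk of 9-BBN and the monosubstituted alkene secure, and transfer of the primary alkyl group in preference to the secondary bicyclic B–C bonds, which is the normal order for B-alkyl-9-BBN borates. β-Hydride elimination from the alkylpalladium intermediate is held back by the wide bite angle of dppf, and the ester keeps the C4 oxygen free of acidic hydrogen while the borane is present.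

Step 7
Reactants: 13 (2S,4S,6S)-2-[3,4-bis(benzyloxy)-5-methoxyphenyl]-6-{2-[4-(benzyloxy)-3-methoxyphenyl]ethyl}oxan-4-ol
Product: 14 (2S,4S,6S)-2-(3,4-dihydroxy-5-methoxyphenyl)-6-[2-(4-hydroxy-3-methoxyphenyl)ethyl]oxan-4-ol (CNP0399218.2)
Conditions: H2 (1 atm), Pd/C (palladium on carbon, 10 wt%), EtOAc, rt, product handled under N2
Reagents that add atoms: none
Why: Catalytic hydrogenolysis should cleave the three aryl benzyl ethers under neutral conditions mild enough to leave the cyclic benzylic C2–O1 bond of ring B and the three stereocenters intact.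

Compound list
1 | 3,4-dihydroxy-5-methoxybenzaldehyde | COc1cc(C=O)cc(O)c1O | starting material
2 | 3,4-bis(benzyloxy)-5-methoxybenzaldehyde | COc1cc(C=O)cc(OCc2ccccc2)c1OCc1ccccc1 | intermediate
3 | acrolein (prop-2-enal) | C=CC=O | starting material
4 | (R)-hexa-1,5-dien-3-yl diisopinocampheylborinate (isopinocampheyl groups from (−)-α-pinene) | C=C[C@H](OB([C@H]1C[C@H]2C[C@@H]([C@@H]1C)C2(C)C)[C@H]1C[C@H]2C[C@@H]([C@@H]1C)C2(C)C)CC=C | intermediate
5 | (R)-hexa-1,5-dien-3-ol | C=C[C@H](O)CC=C | intermediate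
6 | (2S,4R,6R)-2-[3,4-bis(benzyloxy)-5-methoxyphenyl]-6-ethenyloxan-4-yl trifluoroacetate (all-cis) | C=C[C@H]1C[C@@H](OC(=O)C(F)(F)F)C[C@@H](c2cc(OCc3ccccc3)c(OCc3ccccc3)c(OC)c2)O1 | intermediate
7 | (2S,4R,6R)-2-[3,4-bis(benzyloxy)-5-methoxyphenyl]-6-ethenyloxan-4-ol (all-cis) | C=C[C@H]1C[C@@H](O)C[C@@H](c2cc(OCc3ccccc3)c(OCc3ccccc3)c(OC)c2)O1 | intermediate
8 | (2S,4S,6R)-2-[3,4-bis(benzyloxy)-5-methoxyphenyl]-6-ethenyloxan-4-yl 4-nitrobenzoate | C=C[C@H]1C[C@H](OC(=O)c2ccc(cc2)[N+](=O)[O-])C[C@@H](c2cc(OCc3ccccc3)c(OCc3ccccc3)c(OC)c2)O1 | intermediate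
9 | 4-bromo-2-methoxyphenol | COc1cc(Br)ccc1O | starting material
10 | 1-(benzyloxy)-4-bromo-2-methoxybenzene | COc1cc(Br)ccc1OCc1ccccc1 | intermediate
11 | (2S,4S,6S)-2-[3,4-bis(benzyloxy)-5-methoxyphenyl]-6-[2-(9-borabicyclo[3.3.1]nonan-9-yl)ethyl]oxan-4-yl 4-nitrobenzoate | B1(CC[C@H]2C[C@H](OC(=O)c3ccc(cc3)[N+](=O)[O-])C[C@@H](c3cc(OCc4ccccc4)c(OCc4ccccc4)c(OC)c3)O2)C2CCCC1CCC2 | intermediate
12 | (2S,4S,6S)-2-[3,4-bis(benzyloxy)-5-methoxyphenyl]-6-{2-[4-(benzyloxy)-3-methoxyphenyl]ethyl}oxan-4-yl 4-nitrobenzoate | COc1cc(CC[C@H]2C[C@H](OC(=O)c3ccc(cc3)[N+](=O)[O-])C[C@@H](c3cc(OCc4ccccc4)c(OCc4ccccc4)c(OC)c3)O2)ccc1OCc1ccccc1 | intermediate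
13 | (2S,4S,6S)-2-[3,4-bis(benzyloxy)-5-methoxyphenyl]-6-{2-[4-(benzyloxy)-3-methoxyphenyl]ethyl}oxan-4-ol | COc1cc(CC[C@H]2C[C@H](O)C[C@@H](c3cc(OCc4ccccc4)c(OCc4ccccc4)c(OC)c3)O2)ccc1OCc1ccccc1 | intermediate
14 | (2S,4S,6S)-2-(3,4-dihydroxy-5-methoxyphenyl)-6-[2-(4-hydroxy-3-methoxyphenyl)ethyl]oxan-4-ol | COc1cc(CC[C@H]2C[C@H](O)C[C@@H](c3cc(O)c(O)c(OC)c3)O2)ccc1O | target

Total step count: 7.
Longest linear sequence: 5 steps (steps 1, 3, 4, 6, 7 from compound 1; equally steps 2, 3, 4, 6, 7 from compound 3).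

Steps most likely to fail

Step 3 (Prins cyclisation). The oxocarbenium ion can equilibrate by 2-oxonia-Cope rearrangement, and its electron-rich benzylic C–O bond can ionise. Enantiomeric purity would then erode and aldehyde partners would be exchanged; the acid may also oligomerise the dienol. The fallback avoids cationic ring closure altogether; it sets out from 2 and 3 and comes back to the route at 8, bypassing step 4. Claisen–Schmidt condensation of 2 with acetone (aq NaOH) should give (E)-4-[3,4-bis(benzyloxy)-5-methoxyphenyl]but-3-en-2-one F1. Its boron enolate, formed with Et3N and the enantiomer of Ipc2BCl that leads to the (5R)-aldol, would add to 3 at −78 °C to give, after work-up, (1E,5R)-1-[3,4-bis(benzyloxy)-5-methoxyphenyl]-5-hydroxyhepta-1,6-dien-3-one F2; the enantioselectivity of this methyl ketone aldol is expected to be moderate. Acid-catalysed 6-endo oxa-Michael closure under thermodynamic control (Amberlyst-15, CH2Cl2) should give the 2,6-cis ketone (2S,6R)-2-[3,4-bis(benzyloxy)-5-methoxyphenyl]-6-ethenyloxan-4-one F3. Equatorial hydride delivery by LiBH(s-Bu)3 in THF at −78 °C should give the axial alcohol (2S,4S,6R)-2-[3,4-bis(benzyloxy)-5-methoxyphenyl]-6-ethenyloxan-4-ol F4, which 4-nitrobenzoyl chloride and pyridine would convert into 8.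

Step 7 (hydrogenolysis). Reductive cleavage of the benzylic C2–O1 bond of ring B may compete with O-debenzylation because ring C is electron-rich, and the freed catechol may oxidise in air. The fallback sets out from 13 and comes back at 14 by a non-reductive, Lewis-acid dealkylation: BCl3 with pentamethylbenzene as benzyl-cation scavenger in CH2Cl2 at −78 °C, then methanol quench. This fallback makes no new compound (F0).

Step 6 (hydroboration/coupling). Transmetalation of the primary alkyl borate may be slow relative to protodeboronation or β-hydride elimination, which would give the reduced ethyl compound or an isomerised alkene in place of the coupled product. The fallback forms the same aryl–carbon bond by a Heck arylation; it sets out from 8 and 10 and comes back at 14. Pd(OAc)2, P(o-tol)3, n-Bu4NCl and NaHCO3 in DMF at 90 °C should arylate the terminal carbon of the vinyl group to give (2S,4S,6R)-2-[3,4-bis(benzyloxy)-5-methoxyphenyl]-6-{(E)-2-[4-(benzyloxy)-3-methoxyphenyl]ethenyl}oxan-4-yl 4-nitrobenzoate F5. K2CO3 in MeOH would remove the ester to give (2S,4S,6R)-2-[3,4-bis(benzyloxy)-5-methoxyphenyl]-6-{(E)-2-[4-(benzyloxy)-3-methoxyphenyl]ethenyl}oxan-4-ol F6. The hydrogenation conditions of step 7 (H2, Pd/C, EtOAc) would then saturate the alkene and cleave the benzyl ethers in one operation to give 14.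

Further compounds
F1 | step 3 | (E)-4-[3,4-bis(benzyloxy)-5-methoxyphenyl]but-3-en-2-one | CC(=O)/C=C/c1cc(OCc2ccccc2)c(OCc2ccccc2)c(OC)c1
F2 | step 3 | (1E,5R)-1-[3,4-bis(benzyloxy)-5-methoxyphenyl]-5-hydroxyhepta-1,6-dien-3-one | C=C[C@H](O)CC(=O)/C=C/c1cc(OCc2ccccc2)c(OCc2ccccc2)c(OC)c1
F3 | step 3 | (2S,6R)-2-[3,4-bis(benzyloxy)-5-methoxyphenyl]-6-ethenyloxan-4-one | C=C[C@H]1CC(=O)C[C@@H](c2cc(OCc3ccccc3)c(OCc3ccccc3)c(OC)c2)O1
F4 | step 3 | (2S,4S,6R)-2-[3,4-bis(benzyloxy)-5-methoxyphenyl]-6-ethenyloxan-4-ol | C=C[C@H]1C[C@H](O)C[C@@H](c2cc(OCc3ccccc3)c(OCc3ccccc3)c(OC)c2)O1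
F5 | step 6 | (2S,4S,6R)-2-[3,4-bis(benzyloxy)-5-methoxyphenyl]-6-{(E)-2-[4-(benzyloxy)-3-methoxyphenyl]ethenyl}oxan-4-yl 4-nitrobenzoate | COc1cc(/C=C/[C@H]2C[C@H](OC(=O)c3ccc(cc3)[N+](=O)[O-])C[C@@H](c3cc(OCc4ccccc4)c(OCc4ccccc4)c(OC)c3)O2)ccc1OCc1ccccc1
F6 | step 6 | (2S,4S,6R)-2-[3,4-bis(benzyloxy)-5-methoxyphenyl]-6-{(E)-2-[4-(benzyloxy)-3-methoxyphenyl]ethenyl}oxan-4-ol | COc1cc(/C=C/[C@H]2C[C@H](O)C[C@@H](c3cc(OCc4ccccc4)c(OCc4ccccc4)c(OC)c3)O2)ccc1OCc1ccccc1
F0 | step 7 | none | none
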